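**Plan**

1. Locants: ring C1' (CH carrying the chain), C2' (CMe2), C3' (CHBr), C4', C5', C6' (C=CH2); chain C5 (CH2 on C1') to C1 (CH2Br). Cuts, in retrosynthetic order: C2 carbinol (ketone reduction), C1–C2 (ester plus LiCH2Br), C3=C4 (Z-olefination of a C4 aldehyde), C6'=CH2 (ketone methylenation), C3'–Br (axial alcohol from a ketone), ring bond C2'–C3', C1'–C2' (isopropenyl conjugate addition), C6'–C1' (aldehyde alkynylation).
2. Enabling feature: C2' is a gem-dimethyl quaternary carbon between the CH C1' and the heteroatom-bearing C3'. An isopropenyl group on C1' is therefore a latent tertiary C2' radical (H• supplies the second methyl), and C3' can be a nitrile carbon that closes ring C1'–C6' and emerges as a ketone.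
3. C6' (kept oxygenated) and C4 (kept as acyl) are 1,4-related through C1' and C5, so they are stored as a γ-lactone (temporary oxolanone ring). This leaves isopropenyl as the only alkene and the nitrile as the only radical acceptor; the lactone is opened later to the C6' ketone and C4 aldehyde.
4. Forward order: butenolide, trans-disubstituted lactone, cyclohexane ring (trans-fused keto lactone), C3' bromide, lactone opening, chain grown from C4 to C1.
5. Stereochemistry: one catalytic centre (C6' carbinol, later erased) sets C1' by anti cuprate addition; C1' in the locked chair sets C3' (equatorial hydride attack, then SN2 inversion). The alkene is Z by Still–Gennari olefination, and C2 is set by CBS reagent control.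

Key step: step 4

Assumption: (R,R)-ProPhenol is taken to deliver the alkynylzinc to the Re face of aldehyde 1; if the sense is the opposite, the (S,S)-ligand is used and nothing else changes.

**Route**

Step 1
Reactants: 1 4-oxobutanenitrile; 2 methyl propiolate
Product: 3 methyl (4S)-6-cyano-4-hydroxyhex-2-ynoate
Conditions: (R,R)-ProPhenol (10 mol %), Me2Zn (3 equiv), Ph3P=O (20 mol %), toluene, 4 °C; then 1 M HCl
Reagents that add atoms: none
Why: Zinc–ProPhenol-catalysed asymmetric alkynylation of an aldehyde, in which the dinuclear zinc catalyst holds aldehyde and zinc acetylide and should deliver the alkynyl group to the Re face, setting the (S)-carbinol (future C6') that relays the ring stereochemistry; the nitrile is inert to Me2Zn.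

Step 2
Reactants: 3 methyl (4S)-6-cyano-4-hydroxyhex-2-ynoate
Product: 5 3-[(2S)-5-oxo-2,5-dihydrofuran-2-yl]propanenitrile, via Z-hydroxy enoate 4 (not isolated)
Conditions: H2 (1 atm), Pd/CaCO3 poisoned with Pb(OAc)2 (Lindlar catalyst), quinoline, EtOAc, rt; then camphorsulfonic acid (cat.), CH2Cl2, rt
Reagents that add atoms: none
Why: Lindlar semihydrogenation should stop at the cis-alkene, whose γ-hydroxyl then lactonises onto the methyl ester to give the butenolide without touching the stereocentre or the nitrile.

Step 3
Reactants: 5 3-[(2S)-5-oxo-2,5-dihydrofuran-2-yl]propanenitrile; 6 isopropenylmagnesium bromide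
Product: 7 3-[(2S,3S)-5-oxo-3-(prop-1-en-2-yl)oxolan-2-yl]propanenitrile
Conditions: 6 (1.5 equiv), CuBr·SMe2 (20 mol %), THF, −78 to −40 °C; then 1 M HCl
Reagents that add atoms: none
Why: Copper-catalysed conjugate addition of a Grignard reagent to a γ-substituted butenolide, in which the isopropenyl group should add to the β-carbon anti to the γ-cyanoethyl group, giving the trans lactone and thereby the C1' configuration; the nitrile does not react at this temperature.

Step 4
Reactants: 7 3-[(2S,3S)-5-oxo-3-(prop-1-en-2-yl)oxolan-2-yl]propanenitrile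
Product: 9 (3aS,7aS)-4,4-dimethylhexahydro-1-benzofuran-2,5-dione, via cyclic ketimine 8 (not isolated)
Conditions: Fe(acac)3 (50 mol %), PhSiH3 (2.5 equiv), EtOH, 60 °C; then 1 M HCl, THF, rt
Reagents that add atoms: water, O
Why: An iron hydride formed from Fe(acac)3, PhSiH3 and EtOH transfers a hydrogen atom to the CH2 terminus of the isopropenyl group (Markovnikov), giving the tertiary radical at the future C2', which adds to the nitrile carbon (future C3'); the iminyl radical is reduced and protonated to ketimine 8, and acid hydrolysis gives the ketone. The closest known reaction type is the iron-hydride hydrogen-atom-transfer reductive cyclisation of alkenyl nitriles to cyclic ketones (and of alkene-tethered ketones to cycloalkanols). The cyclohexane ring closes in the 6-exo-dig mode and is trans-fused to the oxolanone because the two reacting arms were placed trans in step 3. No stereocentre is created: C2' becomes a non-stereogenic gem-dimethyl carbon and the two existing centres are not involved. The step needs chemoselective and regioselective hydrogen-atom transfer, secured by isopropenyl being the only alkene (the C6' and C4 functions are stored in the lactone) and by the preference for the tertiary radical. It also needs cyclisation to outrun reduction of that radical, which the ring-bound, gauche disposition of the two arms should favour.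

Step 5
Reactants: 9 (3aS,7aS)-4,4-dimethylhexahydro-1-benzofuran-2,5-dione
Product: 10 (3aS,5R,7aS)-5-hydroxy-4,4-dimethylhexahydro-1-benzofuran-2(3H)-one
Conditions: LiBH(s-Bu)3 (L-Selectride, 1.2 equiv), THF, −78 °C; then AcOH
Reagents that add atoms: none
Why: Bulky-hydride reduction of a 2,2-dimethylcyclohexanone held in one chair by the trans ring fusion, where hydride should enter along the equatorial trajectory to give the axial 5R alcohol (trans to the C3a carbon substituent); the lactone is not reduced at −78 °C.

Step 6
Reactants: 10 (3aS,5R,7aS)-5-hydroxy-4,4-dimethylhexahydro-1-benzofuran-2(3H)-one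
Product: 11 (3aS,5S,7aS)-5-bromo-4,4-dimethylhexahydro-1-benzofuran-2(3H)-one
Conditions: CBr4 (2 equiv), PPh3 (2.2 equiv), CH2Cl2, 0 °C to rt
Reagents that add atoms: carbon tetrabromide, BrC(Br)(Br)Br
Why: Appel bromination, in which the alkoxyphosphonium ion, kept axial by the trans-fused lactone, should be displaced by bromide with SN2 inversion to the equatorial 5S bromide, cis to the C1' substituent as in the target.

Step 7
Reactants: 11 (3aS,5S,7aS)-5-bromo-4,4-dimethylhexahydro-1-benzofuran-2(3H)-one
Product: 12 (1S,2S,4S)-4-bromo-2-(2-hydroxyethyl)-3,3-dimethylcyclohexan-1-ol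
Conditions: i-Bu2AlH (3.5 equiv), CH2Cl2, −78 to 0 °C; then aq. potassium sodium tartrate
Reagents that add atoms: none
Why: Aluminium hydride reduction of the lactone to the diol opens the temporary ring; the hindered secondary bromide is inert to i-Bu2AlH and no stereocentre is touched.

Step 8
Reactants: 12 (1S,2S,4S)-4-bromo-2-(2-hydroxyethyl)-3,3-dimethylcyclohexan-1-ol
Product: 13 2-[(1S,3S)-3-bromo-2,2-dimethyl-6-oxocyclohexyl]acetaldehyde
Conditions: (COCl)2, DMSO, CH2Cl2, −78 °C; then Et3N, −78 to 0 °C
Reagents that add atoms: none
Why: Swern oxidation activates both hydroxyls as alkoxysulfonium ions before base is added, so ketone and aldehyde should form together and the γ-hydroxy aldehyde cannot close to a lactol and re-oxidise to the lactone; C1', now α to the ketone, already has the more stable configuration (chain and bromine both equatorial).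

Step 9
Reactants: 13 2-[(1S,3S)-3-bromo-2,2-dimethyl-6-oxocyclohexyl]acetaldehyde; 14 ethyl 2-[bis(2,2,2-trifluoroethoxy)phosphoryl]propanoate
Product: 15 ethyl (2Z)-4-[(1S,3S)-3-bromo-2,2-dimethyl-6-oxocyclohexyl]-2-methylbut-2-enoate
Conditions: 14 (1.2 equiv), KN(SiMe3)2 (1.15 equiv), 18-crown-6, THF, −78 °C
Reagents that add atoms: none
Why: Still–Gennari olefination, in which the electron-poor phosphonate under dissociating conditions collapses kinetically to the (Z)-trisubstituted enoate; the aldehyde should react in preference to the hindered ketone at −78 °C.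

Step 10
Reactants: 15 ethyl (2Z)-4-[(1S,3S)-3-bromo-2,2-dimethyl-6-oxocyclohexyl]-2-methylbut-2-enoate
Product: 16 ethyl (2Z)-4-[(1R,3S)-3-bromo-2,2-dimethyl-6-methylidenecyclohexyl]-2-methylbut-2-enoate
Conditions: Zn, CH2Br2, TiCl4, THF/CH2Cl2, 0 °C to rt
Reagents that add atoms: dibromomethane, BrCBr
Why: Lombardo–Takai methylenation, whose non-basic gem-dimetallic methylene reagent should convert the hindered, enolisable ketone into the exocyclic alkene without epimerising C1', without attacking the enoate and without base-induced loss of the γ-bromide.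

Step 11
Reactants: 16 ethyl (2Z)-4-[(1R,3S)-3-bromo-2,2-dimethyl-6-methylidenecyclohexyl]-2-methylbut-2-enoate
Product: 17 (3Z)-1-bromo-5-[(1R,3S)-3-bromo-2,2-dimethyl-6-methylidenecyclohexyl]-3-methylpent-3-en-2-one
Conditions: CH2Br2 (1.5 equiv), MeLi·LiBr (1.4 equiv, slow addition), THF, −78 °C; then AcOH, −78 °C
Reagents that add atoms: dibromomethane, BrCBr
Why: Acylation of a halomethyllithium carbenoid by an ester, in which bromomethyllithium made by Br/Li exchange in the presence of the ester adds 1,2 and the tetrahedral lithium alkoxide should persist at −78 °C until the acid quench releases the bromomethyl ketone.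

Step 12
Reactants: 17 (3Z)-1-bromo-5-[(1R,3S)-3-bromo-2,2-dimethyl-6-methylidenecyclohexyl]-3-methylpent-3-en-2-one
Product: 18 (2S,3Z)-1-bromo-5-[(1R,3S)-3-bromo-2,2-dimethyl-6-methylidenecyclohexyl]-3-methylpent-3-en-2-ol
Conditions: (S)-2-methyl-CBS-oxazaborolidine (20 mol %), catecholborane (1.5 equiv), toluene, −78 °C; then MeOH, pH 7 buffer
Reagents that add atoms: none
Why: CBS reduction, in which the (S)-oxazaborolidine should bind the ketone with the α-branched Z-alkenyl group as the large substituent and CH2Br as the small one, delivering hydride 1,2 to give the (S)-bromohydrin; catecholborane at −78 °C does not hydroborate the alkenes.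

**Compound list**

1 | 4-oxobutanenitrile | N#CCCC=O | starting material
2 | methyl propiolate | C#CC(=O)OC | starting material
3 | methyl (4S)-6-cyano-4-hydroxyhex-2-ynoate | COC(=O)C#C[C@H](CCC#N)O | intermediate
4 | methyl (2Z,4S)-6-cyano-4-hydroxyhex-2-enoate | COC(=O)/C=C\[C@H](CCC#N)O | intermediate (not isolated)
5 | 3-[(2S)-5-oxo-2,5-dihydrofuran-2-yl]propanenitrile | O=C1C=C[C@H](CCC#N)O1 | intermediate
6 | isopropenylmagnesium bromide | C=C(C)[Mg]Br | starting material
7 | 3-[(2S,3S)-5-oxo-3-(prop-1-en-2-yl)oxolan-2-yl]propanenitrile | O=C1C[C@@H](C(C)=C)[C@H](CCC#N)O1 | intermediate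
8 | (3aS,7aS)-5-imino-4,4-dimethylhexahydro-1-benzofuran-2(3H)-one | O=C1C[C@H]2C(C)(C)C(=N)CC[C@@H]2O1 | intermediate (not isolated)
9 | (3aS,7aS)-4,4-dimethylhexahydro-1-benzofuran-2,5-dione | O=C1C[C@H]2C(C)(C)C(=O)CC[C@@H]2O1 | intermediate
10 | (3aS,5R,7aS)-5-hydroxy-4,4-dimethylhexahydro-1-benzofuran-2(3H)-one | O=C1C[C@H]2C(C)(C)[C@H](O)CC[C@@H]2O1 | intermediate
11 | (3aS,5S,7aS)-5-bromo-4,4-dimethylhexahydro-1-benzofuran-2(3H)-one | O=C1C[C@H]2C(C)(C)[C@@H](Br)CC[C@@H]2O1 | intermediate
12 | (1S,2S,4S)-4-bromo-2-(2-hydroxyethyl)-3,3-dimethylcyclohexan-1-ol | OCC[C@H]1C(C)(C)[C@@H](Br)CC[C@@H]1O | intermediate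
13 | 2-[(1S,3S)-3-bromo-2,2-dimethyl-6-oxocyclohexyl]acetaldehyde | O=CC[C@H]1C(C)(C)[C@@H](Br)CCC1=O | intermediate
14 | ethyl 2-[bis(2,2,2-trifluoroethoxy)phosphoryl]propanoate | CCOC(=O)C(C)P(=O)(OCC(F)(F)F)OCC(F)(F)F | starting material
15 | ethyl (2Z)-4-[(1S,3S)-3-bromo-2,2-dimethyl-6-oxocyclohexyl]-2-methylbut-2-enoate | CCOC(=O)/C(C)=C\C[C@H]1C(C)(C)[C@@H](Br)CCC1=O | intermediate
16 | ethyl (2Z)-4-[(1R,3S)-3-bromo-2,2-dimethyl-6-methylidenecyclohexyl]-2-methylbut-2-enoate | CCOC(=O)/C(C)=C\C[C@H]1C(C)(C)[C@@H](Br)CCC1=C | intermediate
17 | (3Z)-1-bromo-5-[(1R,3S)-3-bromo-2,2-dimethyl-6-methylidenecyclohexyl]-3-methylpent-3-en-2-one | BrCC(=O)/C(C)=C\C[C@H]1C(C)(C)[C@@H](Br)CCC1=C | intermediate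
18 | (2S,3Z)-1-bromo-5-[(1R,3S)-3-bromo-2,2-dimethyl-6-methylidenecyclohexyl]-3-methylpent-3-en-2-ol | C=C1CC[C@H](Br)C(C)(C)[C@@H]1C/C=C(/C)[C@H](O)CBr | target

**Step count and risks**

Total steps: 12. Longest linear sequence: 12 (from 1 to 18).

Steps most likely to fail:

Step 6. Backside attack at the neopentyl C3' is slow, so E2 loss of the axial oxyphosphonium group (an anti-periplanar axial hydrogen is available) and a 1,2-methyl shift after partial ionisation may outrun substitution. Fallback: setting out from 10, the alcohol is converted with Tf2O and pyridine (CH2Cl2, −20 °C) into the discrete sulfonate (3aS,5R,7aS)-4,4-dimethyl-2-oxooctahydro-1-benzofuran-5-yl trifluoromethanesulfonate F1. This is displaced by Bu4NBr in toluene at rt (non-basic bromide in a non-ionising medium), which should give the inverted bromide and return to the route at 11.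

Step 4. Addition of the tertiary radical to the nitrile is slow, so reduction of the radical to the isopropyl compound or hydrogen transfer from the CH2 next to the nitrile may compete, the more so as the ring must close trans-fused. Fallback: setting out from 7, i-Bu2AlH (2.2 equiv, CH2Cl2, −78 °C, aqueous acid work-up) reduces the nitrile to the aldehyde and the lactone to the lactol, giving 3-[(2S,3S)-5-hydroxy-3-(prop-1-en-2-yl)oxolan-2-yl]propanal F2. Under the same Fe(acac)3/PhSiH3/EtOH conditions the tertiary radical adds to the aldehyde carbonyl, a much faster 6-exo-trig acceptor, to give (3aS,7aS)-4,4-dimethyloctahydro-1-benzofuran-2,5-diol F3 as a mixture at both carbinol carbons, which does not matter. Dess–Martin periodinane then oxidises lactol and secondary alcohol together, returning to the route at 9.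

Step 11. The carbenoid may decompose before it adds, the tetrahedral intermediate may collapse early and take up a second equivalent, or conjugate addition may erode the Z geometry. Fallback: setting out from 16, MeNHOMe·HCl and i-PrMgCl (THF, −20 °C) convert the ester into (2Z)-4-[(1R,3S)-3-bromo-2,2-dimethyl-6-methylidenecyclohexyl]-N-methoxy-N,2-dimethylbut-2-enamide F4. Its chelated tetrahedral adduct with bromomethyllithium (CH2Br2, MeLi·LiBr, −78 °C) is stable until the acid quench, returning to the route at 17.

**Further compounds**

F1 | step 6 | (3aS,5R,7aS)-4,4-dimethyl-2-oxooctahydro-1-benzofuran-5-yl trifluoromethanesulfonate | O=C1C[C@H]2C(C)(C)[C@H](OS(=O)(=O)C(F)(F)F)CC[C@@H]2O1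
F2 | step 4 | 3-[(2S,3S)-5-hydroxy-3-(prop-1-en-2-yl)oxolan-2-yl]propanal | O=CCC[C@@H]1OC(O)C[C@H]1C(C)=C
F3 | step 4 | (3aS,7aS)-4,4-dimethyloctahydro-1-benzofuran-2,5-diol | OC1C[C@H]2C(C)(C)C(O)CC[C@@H]2O1
F4 | step 11 | (2Z)-4-[(1R,3S)-3-bromo-2,2-dimethyl-6-methylidenecyclohexyl]-N-methoxy-N,2-dimethylbut-2-enamide | CON(C)C(=O)/C(C)=C\C[C@H]1C(C)(C)[C@@H](Br)CCC1=C
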